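## Analysis of the target

The target 14 is methyl (3R,7E)-10-[5-(furan-3-ylmethyl)furan-3-yl]-3,7-dimethyldec-7-enoate. Numbering from the ester carbon as C1, the ten-carbon chain carries a methyl-bearing stereocentre at C3 and an E-trisubstituted olefin at C7=C8. C10 is bonded to the β-carbon of ring A, a 2,4-disubstituted furan (chain at its C4), whose C2 is linked through a methylene to C3 of a second furan, ring B.

C3 (R) is the only stereocentre. It is a purely alkyl-substituted methine, β to the ester and four bonds from the olefin, so nothing in the molecule can relay or correct its configuration. It has to come from a reagent- or catalyst-controlled event. The E geometry of C7=C8 is a second, independent stereochemical element.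

The sensitive groups are the two electron-rich furans (intolerant of strong acid, electrophilic oxidants and anodic conditions), the doubly furylic CH2, and the methyl ester, which limits strongly basic or nucleophilic reagents. The difficulties are therefore the isolated methyl stereocentre, the stereodefined trisubstituted olefin, the 2,4-pattern of ring A (not what direct substitution of a furan delivers), and an order of events in which the furans meet only mild conditions.

The strategy rests on the C4–C5–C6 trimethylene link between C3 and C7. Its C4–C5 bond joins two carbons with no polar handle, and each maps onto a carboxylic acid: C4 onto the free carboxyl arm of the half-ester 2, and C5 onto the carboxyl of the alkynoic acid 3.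

## Retrosynthetic reasoning

**C8–C9.** The first cut is the single bond between olefinic C8 and the ethylene tether of ring A. It divides 14 into a furan-free chain, the alkenyl iodide 6 (ester, C3 and the complete E-olefin), and an ester-free bis-furan, the vinylfuran 12. The vinyl group of 12 becomes C9–C10 after hydroboration to the alkylborane 13. Cutting here rather than at C9–C10 or C10–ring A avoids furylmethyl electrophiles and skipped-diene intermediates. The two sets of sensitive groups then meet only once, in a palladium-catalysed sp3–sp2 coupling under weakly basic conditions at room temperature. The forward reaction must place boron only on the terminal vinyl carbon and transfer the alkyl group to C8 with retention of olefin geometry.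

**C8–I, C8–B and C7–CH3.** The iodide 6 is traced to the alkenylboronate 5, and 5 to the terminal alkyne 4 by removing the C7 methyl group and the boron together. A syn methylboration places both on the same side of the former triple bond, so the E geometry is fixed by mechanism and not by a thermodynamic preference. An alkyne is the latent olefin because it is inert to the preceding bond construction. The forward steps must deliver boron to C8 and methyl to C7, tolerate the methyl ester, and exchange boron for iodine without changing geometry.

**C4–C5 (key disconnection).** Alkyne 4 is cut in the middle of its unfunctionalised trimethylene into the half-ester 2 and the alkynoic acid 3. A polar construction here would need an activating group that must later be removed, or an alkyl organometallic next to an ester. At C4–C5 both carbons are carboxyl-derived, so the bond can arise from two primary radicals generated by anodic decarboxylation. C3 is one carbon from the new bond and is not involved. The gain is a one-step union of the chiral C1–C4 piece with the C5–C8 alkyne, with ester and alkyne already at their final oxidation levels and no protecting groups. The forward reaction must favour the crossed coupling over the two symmetrical ones and keep the radicals from being oxidised further.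

**Desymmetrisation.** The two arms of 2 differ only in which carboxyl is esterified, so 2 is traced to the prochiral diester 1 by distinguishing its enantiotopic ester groups with an esterase. No skeletal bond is made. Absolute configuration at C3 is obtained from a symmetrical compound.

**Vinyl–ring A.** The vinylfuran 12 is cut at the bond between the vinyl group and C4 of ring A, giving the bromofuran 11. The vinyl group is installed last in this branch because a vinylfuran would not survive the acid used to form the methylene bridge.

**Methylene bridge.** The bridging CH2 of 11 is traced to the carbinol 10 by restoring a hydroxyl group. Carbinol 10 is cut between the carbinol carbon and C3 of ring B into the formylfuran 8 and the lithiofuran 9, made from the bromide 7. The nucleophile sits on ring B, where a β-metallated furan is available by halogen–metal exchange. The 2,4-pattern of ring A is kept as purchased in 8, since substitution of a furan would give the 2,5-pattern.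

## Alternatives that were turned down

**Alternative 1:** Ring A is built at the end instead of being bought.
- Disconnection: the O1–C2 bond of ring A, leading back to the (Z)-enynol A2. Its hydroxymethyl carbon becomes C5 of ring A, its olefin becomes C3 and C4, and its alkyne (capped by ring B) becomes C2 and the bridging CH2.
- Forward key step: a carbophilic catalyst (Ph3PAuCl activated by AgOTf) lets the hydroxyl add 5-exo-dig to the near alkyne carbon. The exocyclic enol ether aromatises by proton shift to the silyl ether A1.
- For: the 2,4-pattern is dictated by the enynol skeleton, the reaction is mild and atom-economic, and no acid-labile difurylcarbinol is needed.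
- Against: A2 needs a second stereodefined trisubstituted olefin (Z) on top of C7=C8, plus a furyl alkyne. C3 still needs its own source. The chain is carried as a silyl ether, so A1 must be deprotected and oxidised in two stages to the ester with both furans present, where electrophilic oxidants are hazardous.
- Comparison: it is stronger on one point, since no cationic chemistry occurs at a furylic carbon. The chosen route buys the 2,4-pattern in 8, forms C4–C5 before any furan exists, ends at the correct oxidation level and is shorter.

**Alternative 2:** The trisubstituted olefin comes from a sigmatropic rearrangement.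
- Disconnection: C5–C6, leading back to the isopropenyl carbinol A4.
- Forward key step: a Johnson–Claisen rearrangement. Heating A4 with MeC(OMe)3 and a trace of weak carboxylic acid gives a mixed ketene acetal that rearranges through a chair, with the carbinol substituent equatorial, to the E-ester A3.
- For: the chair transition state is a dependable source of E-trisubstituted olefins, the reagents are cheap and no transition metal is needed.
- Against: the rearrangement runs hot and acidic on a bis-furan with free α-positions. A3 ends at C4 as an ester, so C1–C3 and the stereocentre are still missing. They would need reduction, activation and a catalytic asymmetric conjugate addition to a crotonate ester, setting C3 late on an organometallic that carries two furans.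
- Comparison: on olefin geometry alone it is at least as dependable as the methylboration, which relies on the regiochemistry of borylcupration, and it is cheaper. It leaves C3 unsolved, whereas the chosen strategy fixes C3 in the first step and then forms the bond this alternative leaves open.

**Alternative 3:** The stereocentre is set last, on the full skeleton.
- Disconnection: none in the skeleton. The C3–H bond is formed from the dienal A6.
- Forward key step: an ene-reductase of the Old Yellow Enzyme family, with its nicotinamide cofactor recycled by a dehydrogenase, adds hydride to C3 and a proton to C2 to give the aldehyde A5.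
- For: A6 is isoprenoid-like and accessible by standard olefination. The asymmetric step is catalytic and aqueous, and β-methyl enals are a typical substrate class for these enzymes.
- Against: a lipophilic C20 bis-furan enal is far from the usual substrates in size and solubility. The 2E and 2Z enals interconvert and lead to opposite enantiomers, so enantiopurity depends on geometric purity. An enzyme giving R must be found by screening. A5 must still be oxidised to the acid and esterified with two furans present, and C2=C3 adds a third geometric element.
- Comparison: it may be stronger on attainable enantiopurity and on access to either enantiomer by enzyme choice. The chosen route sets C3 with an enzyme on a small, well-behaved substrate before anything sensitive exists, and needs no oxidation after the furans are in place.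

Key step: step 2

## Route

Step 1
Reactants: 1 dimethyl 3-methylpentanedioate (dimethyl 3-methylglutarate)
Product: 2 (R)-5-methoxy-3-methyl-5-oxopentanoic acid
Conditions: pig liver esterase, 0.1 M phosphate buffer (pH 7)–MeOH 4:1, −10 °C, pH-stat with 1 M NaOH; then HCl to pH 2, EtOAc extraction
Reagents that add atoms: water, O
Why: Enzymatic desymmetrisation of a prochiral diester: the esterase should hydrolyse the pro-S ester group of the 3-methylglutarate, leaving the ester on the arm that makes C3 R, and low temperature with aqueous methanol sharpens the discrimination. Enantiomeric purity is to be checked on a derivative before the material is carried on.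

Step 2
Reactants: 2 (R)-5-methoxy-3-methyl-5-oxopentanoic acid, 3 pent-4-ynoic acid
Product: 4 methyl (R)-3-methyloct-7-ynoate
Conditions: 2 (1 equiv), 3 (4 equiv), NaOMe (5 mol% of total acid), MeOH, smooth Pt anode and Pt cathode, undivided cell, ca. 250 mA cm−2, 30–40 °C, until the electrolyte turns faintly basic
Reagents that add atoms: none
Why: Mixed Kolbe electrolysis: both carboxylates are discharged at the platinum anode, the acyloxy radicals lose CO2, and the primary radicals MeO2C–CH2–CH(CH3)–CH2• (from 2) and HC≡C–CH2–CH2• (from 3) combine in the radical-rich layer at the electrode to form the C4–C5 bond. The closest known reaction type is the crossed Kolbe coupling of a dicarboxylic acid monoester with an excess of a second aliphatic acid, a standard way of extending methyl-branched chains. No ring is closed and no stereocentre is created; C3 is next to, but not part of, the radical centre and has no pathway to inversion, and methoxide in methanol can only exchange the methyl ester with itself. The first selectivity needed is crossed over symmetrical coupling, which is statistical at best and is therefore pushed toward consumption of the valuable partner 2 by the fourfold excess of 3; the two symmetrical dimers (a volatile C8 diyne and a C12 diester) differ enough from the C10 monoester 4 in boiling point and polarity to be removed by distillation and chromatography. The second is the radical rather than the carbocation (Hofer–Moest) pathway, secured because both radicals are primary and unstabilised (the alkyne of 3 is homopropargylic, not propargylic, to the radical) and because smooth platinum, high current density and a low degree of neutralisation favour radical coupling. The homopropargyl radical has no favourable cyclisation channel, and ester and terminal alkyne are not oxidised at a carboxylate-covered anode, whereas furans would be, which is why this step precedes their introduction.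

Step 3
Reactants: 4 methyl (R)-3-methyloct-7-ynoate
Product: 5 methyl (3R,7E)-3,7-dimethyl-8-(4,4,5,5-tetramethyl-1,3,2-dioxaborolan-2-yl)oct-7-enoate
Conditions: CuCl (10 mol%), Xantphos (10 mol%), NaOtBu (1.5 equiv), B2pin2 (1.3 equiv), MeI (4 equiv), THF, rt
Reagents that add atoms: bis(pinacolato)diboron, CC1(C)OB(OC1(C)C)B1OC(C)(C)C(C)(C)O1; iodomethane, CI
Why: Copper-catalysed formal carboboration (methylboration) of a terminal alkyne: the phosphine-ligated boryl-copper adds syn with boron at the terminal carbon, and the β-boryl alkenylcopper is methylated with retention, so methyl and boron end cis and the chain and boron trans (E). The alkoxide is largely held as the diboron ate complex, so the methyl ester is expected to be tolerated.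

Step 4
Reactants: 5 methyl (3R,7E)-3,7-dimethyl-8-(4,4,5,5-tetramethyl-1,3,2-dioxaborolan-2-yl)oct-7-enoate
Product: 6 methyl (3R,7E)-8-iodo-3,7-dimethyloct-7-enoate
Conditions: NaOMe (3 equiv), MeOH–THF, 0 °C; then I2 (1.5 equiv) in THF, 0 °C; aq Na2S2O3
Reagents that add atoms: iodine, II
Why: Base-mediated iododeboronation of an alkenylboronate: the methoxy boronate is attacked by iodine at the boron-bearing carbon, the tertiary β-cation is stabilised by the C–B bond, and boron departs, giving ipso substitution with retention of the E geometry. Methoxide replaces the usual aqueous hydroxide because its attack on the methyl ester is degenerate.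

Step 5
Reactants: 7 3-bromofuran, 8 4-bromofuran-2-carbaldehyde
Product: 10 (4-bromofuran-2-yl)(furan-3-yl)methanol (racemic), via furan-3-yllithium 9 (not isolated)
Conditions: 7, n-BuLi (1.0 equiv), THF, −78 °C, 20 min; then 8, −78 °C; H2O quench
Reagents that add atoms: none
Why: Bromine–lithium exchange followed by 1,2-addition of the heteroaryllithium to an aldehyde; at −78 °C the 3-lithiofuran does not isomerise to the 2-lithio species and adds to the formyl group much faster than it exchanges with the ring bromine of 8. The carbinol centre forms racemic and is removed in the next step.

Step 6
Reactants: 10 (4-bromofuran-2-yl)(furan-3-yl)methanol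
Product: 11 4-bromo-2-(furan-3-ylmethyl)furan
Conditions: Et3SiH (3 equiv), CF3CO2H (2 equiv, added last and slowly), CH2Cl2, −40 to 0 °C
Reagents that add atoms: none
Why: Ionic hydrogenation of a diheteroaryl carbinol: protonation and loss of water give a cation stabilised by both furans, which takes hydride from the silane. Low temperature, excess silane and the deactivating ring bromine should hold back Friedel–Crafts self-condensation, and the acid-sensitive vinyl group is not yet present.

Step 7
Reactants: 11 4-bromo-2-(furan-3-ylmethyl)furan
Product: 12 4-ethenyl-2-(furan-3-ylmethyl)furan
Conditions: 4,4,5,5-tetramethyl-2-vinyl-1,3,2-dioxaborolane (1.5 equiv), PdCl2(dppf) (5 mol%), K3PO4 (3 equiv), dioxane–H2O 4:1, 80 °C, trace BHT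
Reagents that add atoms: 4,4,5,5-tetramethyl-2-vinyl-1,3,2-dioxaborolane, C=CB1OC(C)(C)C(C)(C)O1
Why: Suzuki–Miyaura coupling of a β-bromofuran with a vinylboronate; nothing else in 11 reacts with zerovalent palladium or phosphate, and the radical inhibitor guards the vinylfuran against polymerisation.

Step 8
Reactants: 12 4-ethenyl-2-(furan-3-ylmethyl)furan, 6 methyl (3R,7E)-8-iodo-3,7-dimethyloct-7-enoate
Product: 14 methyl (3R,7E)-10-[5-(furan-3-ylmethyl)furan-3-yl]-3,7-dimethyldec-7-enoate, via alkylborane 13 (not isolated)
Conditions: 12 (1.3 equiv), 9-BBN (0.5 M in THF, 1.4 equiv), 0 °C to rt; then 6 (1.0 equiv), PdCl2(dppf) (5 mol%), AsPh3 (10 mol%), Cs2CO3 (3 equiv), DMF–THF–H2O, rt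
Reagents that add atoms: none
Why: Anti-Markovnikov hydroboration of the vinyl group by the bulky dialkylborane, then B-alkyl Suzuki–Miyaura coupling with the alkenyl iodide, which forms C8–C9 with retention at the sp2 carbon and so carries the E geometry into C7=C8. Aqueous carbonate at room temperature should leave the methyl ester, both furans and C3 untouched.

## Compound list

1 | dimethyl 3-methylpentanedioate | COC(=O)CC(C)CC(=O)OC | starting material
2 | (R)-5-methoxy-3-methyl-5-oxopentanoic acid | COC(=O)C[C@H](C)CC(=O)O | intermediate
3 | pent-4-ynoic acid | C#CCCC(=O)O | starting material
4 | methyl (R)-3-methyloct-7-ynoate | COC(=O)C[C@H](C)CCCC#C | intermediate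
5 | methyl (3R,7E)-3,7-dimethyl-8-(4,4,5,5-tetramethyl-1,3,2-dioxaborolan-2-yl)oct-7-enoate | COC(=O)C[C@H](C)CCC/C(C)=C/B1OC(C)(C)C(C)(C)O1 | intermediate
6 | methyl (3R,7E)-8-iodo-3,7-dimethyloct-7-enoate | COC(=O)C[C@H](C)CCC/C(C)=C/I | intermediate
7 | 3-bromofuran | Brc1ccoc1 | starting material
8 | 4-bromofuran-2-carbaldehyde | O=Cc1cc(Br)co1 | starting material
9 | furan-3-yllithium | [Li]c1ccoc1 | intermediate
10 | (4-bromofuran-2-yl)(furan-3-yl)methanol (racemic) | OC(c1cc(Br)co1)c1ccoc1 | intermediate
11 | 4-bromo-2-(furan-3-ylmethyl)furan | Brc1coc(Cc2ccoc2)c1 | intermediate
12 | 4-ethenyl-2-(furan-3-ylmethyl)furan | C=Cc1coc(Cc2ccoc2)c1 | intermediate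
13 | 9-{2-[5-(furan-3-ylmethyl)furan-3-yl]ethyl}-9-borabicyclo[3.3.1]nonane | C(Cc1coc(Cc2ccoc2)c1)B1C2CCCC1CCC2 | intermediate
14 | methyl (3R,7E)-10-[5-(furan-3-ylmethyl)furan-3-yl]-3,7-dimethyldec-7-enoate | COC(=O)C[C@H](C)CCC/C(C)=C/CCc1coc(Cc2ccoc2)c1 | target

## Step count and least certain steps

Total: 8 steps. Longest linear sequence: 5 steps (steps 1, 2, 3, 4, 8). The furan branch (steps 5, 6, 7) joins in step 8.

**Step 2 (key step).**
- Most likely failure: loss of the valuable half-ester to symmetrical coupling, since radical pairing is statistical and excess 3 only biases it. Over-oxidation of the radicals to cations (ethers, olefins) and fouling of the anode by alkyne-derived films would lower the crossed yield further. A slower risk is erosion of enantiopurity if acid and ester exchange arms through the cyclic anhydride while 2 stands in the warm electrolyte.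
- Fallback, forming the same C4–C5 bond at nickel instead of at an anode: it sets out from 2 and returns at 4. Acid 2 would be condensed with N-hydroxyphthalimide (N,N′-diisopropylcarbodiimide, cat. DMAP, CH2Cl2) to the redox-active ester 1-(1,3-dioxoisoindolin-2-yl) 5-methyl (S)-3-methylpentanedioate F1. The spatial arrangement is that of 2; only the descriptor changes with the priorities. F1 would undergo nickel-catalysed decarboxylative alkyl–alkyl coupling (NiCl2·glyme, 4,4′-di-tert-butyl-2,2′-bipyridine, THF–DMF, rt) with bis[4-(trimethylsilyl)but-3-yn-1-yl]zinc F2, made from the corresponding silyl-protected homopropargyl bromide through its Grignard reagent and ZnCl2. This would give methyl (R)-3-methyl-8-(trimethylsilyl)oct-7-ynoate F3. Desilylation (K2CO3, MeOH, rt) would return 4.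

**Step 3.**
- Most likely failure: attack of the alkoxide base on the methyl ester (Claisen self-condensation or transesterification). Protonation of the alkenylcopper before methylation, and partial delivery of boron to the internal carbon, are further risks.
- Fallback, replacing steps 3 and 4 by a Negishi carboalumination run at the alcohol oxidation level: it sets out from 4 and returns at 6. Reduction of 4 (LiAlH4, THF, 0 °C) would give (R)-3-methyloct-7-yn-1-ol F4. Zirconium-catalysed methylalumination with iodine quench (Me3Al 3 equiv, Cp2ZrCl2 0.25 equiv, CH2Cl2, 0 °C to rt; then I2, THF, −30 °C) would give (3R,7E)-8-iodo-3,7-dimethyloct-7-en-1-ol F5 by syn addition and iodinolysis with retention. Jones oxidation (CrO3, H2SO4, acetone, 0 °C) would give (3R,7E)-8-iodo-3,7-dimethyloct-7-enoic acid F6. Esterification (MeI, K2CO3, DMF, rt) would return 6.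

**Step 6.**
- Most likely failure: Friedel–Crafts capture of the furan-stabilised cation by a free α-position of another furan (oligomerisation), or acid-induced ring opening, before hydride transfer takes place.
- Fallback, replacing the cationic reduction by a base-mediated one: it sets out from 10 and returns at 11. Oxidation of 10 (MnO2, CH2Cl2, rt) would give (4-bromofuran-2-yl)(furan-3-yl)methanone F7. Wolff–Kishner reduction (N2H4·H2O, KOH, diethylene glycol, 120 then 190 °C) would proceed through [(4-bromofuran-2-yl)(furan-3-yl)methylidene]hydrazine F8 to 11, with no acid present.

**Step 8.**
- Most likely failure: unclean hydroboration of the vinylfuran (boron at the furylic carbon, or addition to a furan ring), protodeboronation of the β-furylethylborane, or transmetalation too slow to compete with decomposition of the alkenyl iodide.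
- Fallback, making the sp3 nucleophile by zinc insertion instead of hydroboration and coupling in a Negishi reaction: it sets out from 11 and returns at 14. Bromine–lithium exchange on 11 (n-BuLi, THF, −78 °C) and opening of ethylene oxide in the presence of BF3·OEt2 would give 2-[5-(furan-3-ylmethyl)furan-3-yl]ethan-1-ol F9. An Appel-type iodination (I2, PPh3, imidazole, CH2Cl2, 0 °C) would give 2-(furan-3-ylmethyl)-4-(2-iodoethyl)furan F10. Zinc insertion (Zn dust, LiCl, THF, rt) would give {2-[5-(furan-3-ylmethyl)furan-3-yl]ethyl}zinc iodide F11. Coupling of F11 with 6 (Pd(OAc)2 2 mol%, SPhos 4 mol%, THF, rt) would give 14.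

## Further compounds

F1 | step 2 | 1-(1,3-dioxoisoindolin-2-yl) 5-methyl (S)-3-methylpentanedioate | COC(=O)C[C@H](C)CC(=O)ON1C(=O)c2ccccc2C1=O
F2 | step 2 | bis[4-(trimethylsilyl)but-3-yn-1-yl]zinc | C[Si](C)(C)C#CCC[Zn]CCC#C[Si](C)(C)C
F3 | step 2 | methyl (R)-3-methyl-8-(trimethylsilyl)oct-7-ynoate | COC(=O)C[C@H](C)CCCC#C[Si](C)(C)C
F4 | step 3 | (R)-3-methyloct-7-yn-1-ol | OCC[C@H](C)CCCC#C
F5 | step 3 | (3R,7E)-8-iodo-3,7-dimethyloct-7-en-1-ol | OCC[C@H](C)CCC/C(C)=C/I
F6 | step 3 | (3R,7E)-8-iodo-3,7-dimethyloct-7-enoic acid | OC(=O)C[C@H](C)CCC/C(C)=C/I
F7 | step 6 | (4-bromofuran-2-yl)(furan-3-yl)methanone | O=C(c1cc(Br)co1)c1ccoc1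
F8 | step 6 | [(4-bromofuran-2-yl)(furan-3-yl)methylidene]hydrazine | NN=C(c1cc(Br)co1)c1ccoc1
F9 | step 8 | 2-[5-(furan-3-ylmethyl)furan-3-yl]ethan-1-ol | OCCc1coc(Cc2ccoc2)c1
F10 | step 8 | 2-(furan-3-ylmethyl)-4-(2-iodoethyl)furan | ICCc1coc(Cc2ccoc2)c1
F11 | step 8 | {2-[5-(furan-3-ylmethyl)furan-3-yl]ethyl}zinc iodide | I[Zn]CCc1coc(Cc2ccoc2)c1
A1 | alternative 1 | tert-butyl{[(3R,7E)-10-[5-(furan-3-ylmethyl)furan-3-yl]-3,7-dimethyldec-7-en-1-yl]oxy}dimethylsilane | CC(C)(C)[Si](C)(C)OCC[C@H](C)CCC/C(C)=C/CCc1coc(Cc2ccoc2)c1
A2 | alternative 1 | (2Z)-2-[(3E,8R)-10-{[tert-butyl(dimethyl)silyl]oxy}-4,8-dimethyldec-3-en-1-yl]-5-(furan-3-yl)pent-2-en-4-yn-1-ol | CC(C)(C)[Si](C)(C)OCC[C@H](C)CCC/C(C)=C/CC/C(CO)=C/C#Cc1ccoc1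
A3 | alternative 2 | methyl (E)-7-[5-(furan-3-ylmethyl)furan-3-yl]-4-methylhept-4-enoate | COC(=O)CC/C(C)=C/CCc1coc(Cc2ccoc2)c1
A4 | alternative 2 | 5-[5-(furan-3-ylmethyl)furan-3-yl]-2-methylpent-1-en-3-ol (racemic) | C=C(C)C(O)CCc1coc(Cc2ccoc2)c1
A5 | alternative 3 | (3R,7E)-10-[5-(furan-3-ylmethyl)furan-3-yl]-3,7-dimethyldec-7-enal | O=CC[C@H](C)CCC/C(C)=C/CCc1coc(Cc2ccoc2)c1
A6 | alternative 3 | (2E,7E)-10-[5-(furan-3-ylmethyl)furan-3-yl]-3,7-dimethyldeca-2,7-dienal | O=C/C=C(\C)CCC/C(C)=C/CCc1coc(Cc2ccoc2)c1
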